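The red run comes first: its open intermediate stops climbing near 63.5%, the mean of its readings at 6.00 h and 10.0 h, and we call that the ceiling.

| flask | substrate | partner | temperature | remark | time |
|---|---|---|---|---|---|
| green | 13 mM | 26 mM | −20 °C | run made earlier |  |
| red | 30 mM | 26 mM | 5 °C | run made earlier |  |
| Friday's | 20 mM | 26.0 mM | 5 °C |  | 15 h |
| Monday's | 20 mM | 26.0 mM | −15 °C |  | 15 h |
| Tuesday's | 20 mM | 26.0 mM | 25 °C |  | 15 h |

| run | time / h | open intermediate / % | target / % |
|---|---|---|---|
| green | 3.00 | 0 | 3 |
| green | 8.00 | 1 | 0 |
| green | 15.0 | 5 | 0 |
| green | 20.0 | 13 | 0 |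
| green | 30.0 | 18 | 0 |
| red | 0.833 | 17 | 6 |
| red | 2.50 | 37 | 1 |
| red | 4.00 | 54 | 0 |
| red | 6.00 | 62 | 1 |
| red | 10.0 | 65 | 5 |

(scatter of a reading: 2 percentage points)

- a reading or a percentage of target counts all its forms, free or not

* the flask that comes out highest in amount of open intermediate, in percent of the substrate charged, or "all alike" when all lie within 1.5 percentage points (Friday's / Monday's / Tuesday's / all alike)
* open intermediate at the end, in percent of the substrate charged, Friday's
* open intermediate at the end, in percent of the substrate charged, Monday's
* open intermediate at the end, in percent of the substrate charged, Tuesday's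

The ceiling is the late end of the curve, so we want the early end too. By its first reading, at 0.833 h, red has opened 0.204 h⁻¹ of its charge per hour. Ceiling over early rate is the filling time 3.11 h, a relaxation time. We join the ends: the share is the ceiling times one minus exp(−time/filling time).

But this assumes that shares ignore the charge and that the ceiling holds at other temperatures, and two runs differing in temperature can't test either.

Friday's stands at red's temperature, and 15 h is long against the filling time, so we expect 63.0%.

Green's last reading gives 0.00600 h⁻¹. Monday's −15 °C lies one part in 5 of the way from green's −20 °C to red's 5 °C, so, taking the logarithm of the rate as straight in temperature, its filling time is 52.3 h and its share 15.8%.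

The same line carried up to Tuesday's 25 °C gives 0.185 h, short against 15 h, so its reading shows what drainage has left. Red's target of 5%, with a scatter of 2 percentage points, can't size that drainage. We say only that Tuesday's lies below the ceiling, and we pick Friday's.

The forecast names Friday's, with 70%, 16% and 22% for Friday's, Monday's and Tuesday's, the last “very uncertain”; its Friday's stands above our 63.0%.

The flasks give Friday's as highest, with 61.6% on Friday's, 13.8% on Monday's and 7.38% on Tuesday's.

    substrate ⇌ open intermediate (K = 2.30, k = 3.20 h⁻¹, Ea = 92.0 kJ mol⁻¹, ΔH = −7.00 kJ mol⁻¹)
    partner → second intermediate (k = 0.170 h⁻¹, Ea = 90.0 kJ mol⁻¹)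
    open intermediate + second intermediate → target (k = 19.0 M⁻¹ h⁻¹, Ea = 52.0 kJ mol⁻¹)
    2 open intermediate → homo product (k = 3.80 M⁻¹ h⁻¹, Ea = 79.0 kJ mol⁻¹)
    crystals ⇌ target, rate k5*(cs5 - [target]) while solid is left; crystals form when [target] > cs5 (solubility = 5.30 mM, k = 5.30 h⁻¹)
    (constants at 25 °C)

At the end of Tuesday's, target holds 63.6% of the charge and homo product 25.6%, each of its units counted as two. Put to Monday's halfway through, at 7.50 h, the filling time gives 8.48%, and the flask then holds 7.27%. At 150 h Monday's holds 59.8% of open intermediate, with 32.2% of its charge still substrate.

The data are simulated on assumed constants.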